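## Structural features

- The target is a type B polyprenylated acylphloroglucinol with a bicyclo[3.3.1]nonane core. Ring A (C1–C2–C3–C4–C5–C9) holds the enolised C2–C3–C4 dione with the 3,4-dihydroxybenzoyl group on C3. Ring B (C1–C9–C5–C6–C7–C8) is a cyclohexanone with the gem-dimethyl carbon C8 and the prenylated methine C7. The rings share C1, C9 and C5.
- There are three stereocentres: the quaternary bridgeheads C1 (prenyl) and C5 (geranyl) and the tertiary C7. C7 sits next to the non-stereogenic C8 and is 1,3 to both bridgeheads. Its prenyl group is equatorial on a chair ring B, trans to the C2–C3–C4 bridge.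
- C1 is a quaternary carbon between the quaternary C8 and two carbonyl carbons. This is the most congested position in the molecule.
- Fragile groups are the four trisubstituted alkenes (acid-induced cyclisation onto the enol oxygen, cation–olefin reactions, electrophilic halogen, hydrogenation), the acidic tricarbonyl, the air-sensitive catechol, and non-enolisable 1,3-dicarbonyl arrays open to retro-Claisen cleavage.
- The real difficulty is placing the two one-carbon arms C2 and C4 cis-diaxial on ring B, joining them through C3, and bringing an aroyl group onto C3 of a hindered trione.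
- The key step uses the fact that C4 and the aroyl carbonyl carbon are 1,3-related through C3. An isoxazole stores exactly this pattern as its C=N carbon and its O-bearing carbon. A nitrile oxide at C4 and an aryl ynone C2(=O)–C3≡C–Ar, held 1,3-diaxial on ring B, can therefore close ring A and deliver the aroyl group in one cycloaddition.

## Logic of the disconnections

**33 to 32.** The C4–O bond is exchanged for C4–N and the two phenolic O–H bonds for O–Si. The free vinylogous acid and catechol are the least robust form, so they appear only in the last step. The forward step must hydrolyse a hindered vinylogous amide under base, because acid would cyclise the prenyl and geranyl groups onto the enol oxygen.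

**32 to 31.** The N–O bond is re-formed. The isoxazole carries C4 and the aroyl carbonyl as a neutral aromatic ring, so no acidic tricarbonyl has to be carried. The forward step needs an N–O reduction that spares four alkenes, which excludes hydrogenation.

**31 to 28 (key).** C3–C4 and the oxygen–aryl-carbon bond are cut. Ring A and the heterocycle open together and leave a monocyclic ring B ketone with two arms. The forward step demands that the arms be cis-diaxial and that oxime and ynone coexist.

**28 to 26 (through 27).** The C=N bond is cut and the aldehyde is masked as its dimethyl acetal. The N–OH group is put in last because it tolerates neither enolate nor oxidation steps. The forward step demands that condensation at the aldehyde outrun conjugate addition to the ynone.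

**26 to 25 to 18 + 23.** The C1–C2 bond is cut as an aldol bond, after adjusting the oxidation level. One bond then brings in C2, C3 and the aryl carbon. The forward step demands enolisation of the shielded C1–H and attack on the α face. The arm must enter last at C1 so that it ends axial.

**23 to 21 to 20 to 19.** The formyl–alkyne bond and the alkyne carbon are cut back to an aryl aldehyde, and the phenols are silylated. Only the silyl ethers have to survive organolithium reagents.

**18 to 15 + 16.** The C1–CH2(prenyl) bond is cut. C1 is the only enolisable position left, so regiochemistry is not at issue. The demand is C-alkylation at a neopentylic enolate carbon.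

**15 to 14 to 13.** The C5–C4 bond is cut to a formyl cation equivalent and a regiodefined silyl enol ether. Geranyl must be on C5 before the arm, so that the arm enters axially, trans to the C7 prenyl group. The forward steps demand thermodynamic regiocontrol of the enol ether and facial control.

**13 to 10 + 11.** The C5–CH2(geranyl) bond is cut. The kinetic enolate forms away from the gem-dimethyl carbon.

**10 to 9 to 8 to 7.** The two C8–CH3 bonds are cut as two conjugate methylations with a dehydrogenation between them. C7 stays γ to the carbonyl throughout and cannot epimerise.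

**7 to 4 + 5 (through 6).** C6–C7 (Michael) and C1=C8 (aldol condensation) are cut. The only absolute stereocentre, C7, is set by aminocatalysis. C1 and C5 are later relayed from it.

**4 to 1 + 2.** The C–C bond is cut as a [3,3] shift of an allyl vinyl ether made from two bulk chemicals.

## Other disconnections considered

**Alternative 1:** The cut is C5–C6 of ring B.
- Forward: the trifluoroacetate salt of 9-amino-9-deoxy-epi-quinine would convert the 2-substituted acrolein of the achiral trione A2 into an iminium ion. One enantiotopic enol carbon (C5) adds to the β-carbon C6, and protonation at C7 should place the formyl group equatorial, giving A1.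
- In favour: one catalytic operation would build the whole bicyclic trione from a flat precursor and set C1, C5 and C7 together.
- Against: A1 has hydrogen on C5, a formyl group on C7 and nothing on C3. Geranyl must then go onto a bridgehead by deprotonation and alkylation of a protected vinylogous ester. The formyl group must be homologated by one carbon before olefination (a direct Wittig reaction would give a 2-methylpropenyl group). C3 must be aroylated late. The iminium ion also carries the quaternary C8 on its α-carbon, which should slow it.
- Comparison: on structure, A1 reaches the bicycle earlier, whereas the chosen plan has every carbon substituent in place before ring A closes. On mechanism, a reversible ionic Michael addition stands against an irreversible pericyclic closure that creates no stereocentre. On step economy, core formation and absolute stereocontrol in one catalytic step is the better of the two. The three deferred C–C bonds would probably cancel that gain.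

**Alternative 2:** The cut is C5–C6 together with the C7–CH2(prenyl) bond.
- Forward: (Bu3Sn)2 under light would abstract bromine from C5 of A4. The dicarbonyl radical closes 6-endo onto the terminal carbon C6 of the 1,1-dimethylallyl group on C1. The C7 radical adds to the allyl sulfone A5, which fragments to leave the prenyl group, giving A3.
- In favour: two C–C bonds, ring B and the C7 stereocentre arise together under neutral conditions. The planar C5 radical means only C1 must be set beforehand.
- Against: 5-exo closure onto C7 competes. The intermolecular capture of a hindered secondary radical must outrun reduction and bromine transfer, and the facial selectivity at C7 rests on steric approach alone. Tin reagents are needed. A3 still requires conversion of the silyloxyethyl group to prenyl, C3 aroylation and demethylation, and enantioenriched A4 must be made first.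
- Comparison: on structure, ring B is closed late on a preformed ring A, the reverse of the chosen order. On mechanism, a radical chain with an intermolecular terminating step stands against a unimolecular cycloaddition whose regiochemistry is fixed by the tether. Alternative 2 is the better plan in avoiding enolate chemistry at the congested C1 and in spending no separate step on C7. The two are equal in leaving a masked tricarbonyl to unveil. About five steps would follow A3, against two after 31.

**Alternative 3:** The cut is C1–C8.
- Forward: TiCl4 would ionise the tertiary alcohol of A7. The β-carbon C1 of one enol ether attacks the C8 cation through a chair with the C7 prenyl group equatorial, and the oxocarbenium at C9 collapses to the ketone, giving A6.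
- In favour: the quaternary C8 and both bridgeheads would be set relative to C7 in one step, with geranyl already on C5. The precursor comes from alkylation of a Birch-type diene.
- Against: a tertiary cation next to a prenyl group, in a molecule with two more trisubstituted alkenes, has cation–olefin and elimination pathways open. TiCl4 threatens the enol ethers. A6 then needs oxidation at C2, prenylation of the bridgehead C1 next to C8, aroylation at C3 and demethylation.
- Comparison: on step economy to the bicycle, Alternative 3 is the better plan. It is the equal of the chosen plan in drawing all stereochemistry from C7. On mechanism, it exposes a polyene to a strong Lewis acid, which the chosen plan never does. On structure, it leaves three late functionalisations of the core where the chosen plan leaves none.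

Key step: step 16

**Conventions and assumptions**
- Locants follow the bicyclic numbering of the target throughout, also for monocyclic ring B compounds: C9 ketone, C1 and C5 its α-carbons, C6 methylene, C7 prenyl methine, C8 dimethyl carbon.
- β is the face of ring B carrying the C7 prenyl group and α the opposite face. In the target C2 and C4 are α (axial) and the C1 prenyl and C5 geranyl groups are β.
- Ar = 3,4-bis(tert-butyldimethylsilyloxy)phenyl.
- A check of 28 and 31 against 33 (C1, C5, C7, E-geranyl, E-oxime, nitrogen on C4, oxygen on the aryl-bearing carbon) shows agreement, so both are used as drawn.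
- Assumption: epimers at a centre that is made planar again later (C5 in 13, C1 in 18, the carbinol carbon in 25) are carried on as mixtures.
- (S)-Limonene would deliver the correct C7 configuration. It would then need a tertiary-cation closure of C1 onto C8 beside the prenyl alkene, so a catalytic Michael–aldol entry is used instead.

## Route

Step 1
Reactants: 1 2-methylbut-3-en-2-ol; 2 ethyl vinyl ether
Product: 4 5-methylhex-4-enal, via allyl vinyl ether 3 (not isolated)
Conditions: H3PO4 (cat.), neat, 140 °C, sealed tube
Reagents that add atoms: none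
Why: Acid-catalysed vinyl transfer gives the allyl vinyl ether 3, which undergoes a Claisen rearrangement; the new alkene carries two methyl groups, so no geometry issue arises.

Step 2
Reactants: 4 5-methylhex-4-enal; 5 but-3-en-2-one
Product: 7 (4S)-4-(3-methylbut-2-en-1-yl)cyclohex-2-en-1-one, via Michael adduct 6 (not isolated)
Conditions: (S)-α,α-diphenylprolinol methyl ether (5 mol %), ethyl 3,4-dihydroxybenzoate (20 mol %), neat, 4 °C; then LiOH, i-PrOH, 25 °C
Reagents that add atoms: none
Why: Enamine-catalysed asymmetric Michael addition followed by intramolecular aldol condensation; the diarylmethyl group of the (S)-catalyst shields one face of the E-enamine, so the enone adds to the open face and sets C7 as drawn. The condensation should be fast enough to limit epimerisation of the α-branched aldehyde.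

Step 3
Reactants: 7 (4S)-4-(3-methylbut-2-en-1-yl)cyclohex-2-en-1-one
Product: 8 trimethyl{[(3S,4S)-3-methyl-4-(3-methylbut-2-en-1-yl)cyclohex-1-en-1-yl]oxy}silane
Conditions: Me2CuLi (from MeLi, CuI), TMSCl, Et2O, −78 °C; Et3N
Reagents that add atoms: lithium dimethylcuprate, [Li+].C[Cu-]C; chlorotrimethylsilane, C[Si](C)(C)Cl
Why: Silyl-accelerated cuprate conjugate addition with in situ enolate trapping; methyl enters trans to the C7 prenyl group, but this C8 centre is removed again in step 4.

Step 4
Reactants: 8 trimethyl{[(3S,4S)-3-methyl-4-(3-methylbut-2-en-1-yl)cyclohex-1-en-1-yl]oxy}silane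
Product: 9 (4S)-3-methyl-4-(3-methylbut-2-en-1-yl)cyclohex-2-en-1-one
Conditions: Pd(OAc)2 (10 mol %), O2 (1 atm), DMSO, 25 °C
Reagents that add atoms: none
Why: Saegusa–Ito oxidation; the palladium enolate at C1 has β-hydrogen only on C8, so the C1=C8 enone forms regiospecifically and C7 (γ) is not touched.

Step 5
Reactants: 9 (4S)-3-methyl-4-(3-methylbut-2-en-1-yl)cyclohex-2-en-1-one
Product: 10 (4S)-3,3-dimethyl-4-(3-methylbut-2-en-1-yl)cyclohexan-1-one
Conditions: Me2CuLi, Et2O, −78 → 0 °C; aq. NH4Cl
Reagents that add atoms: lithium dimethylcuprate, [Li+].C[Cu-]C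
Why: Second cuprate conjugate addition makes C8 the gem-dimethyl carbon, which is no longer stereogenic; C7 is unchanged.

Step 6
Reactants: 10 (4S)-3,3-dimethyl-4-(3-methylbut-2-en-1-yl)cyclohexan-1-one; 11 geranyl bromide
Product: 13 C5-geranyl ring B ketone (C5 epimers), via lithium enolate 12 (not isolated)
Conditions: LiN(i-Pr)2, THF, −78 °C; then 11, −78 → 0 °C
Reagents that add atoms: none
Why: Kinetic deprotonation occurs at C5, away from the neopentylic C1, and the enolate is alkylated by the allylic bromide (SN2); the C5 configuration is irrelevant because C5 is made planar in step 7.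

Step 7
Reactants: 13 C5-geranyl ring B ketone
Product: 14 C9 trimethylsilyl enol ether with the C9=C5 double bond
Conditions: TMSCl, NaI, Et3N, MeCN, 25 °C
Reagents that add atoms: chlorotrimethylsilane, C[Si](C)(C)Cl
Why: Equilibrating silylation with in situ iodotrimethylsilane should favour the more substituted enol ether, which defines C5 as the nucleophilic carbon for step 8.

Step 8
Reactants: 14 C9 trimethylsilyl enol ether with the C9=C5 double bond
Product: 15 ring B ketone with C5 α-dimethoxymethyl and β-geranyl groups
Conditions: HC(OMe)3, TMSOTf (10 mol %), CH2Cl2, −78 °C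
Reagents that add atoms: trimethyl orthoformate, COC(OC)OC
Why: Mukaiyama-type alkylation of a silyl enol ether by the dimethoxycarbenium ion. The electrophile should attack C5 axially on the half-chair with the C7 prenyl group equatorial, on the α face trans to that group, because the β face would need a twist-boat or an axial C7 prenyl group.

Step 9
Reactants: 15 ring B ketone with C5 α-dimethoxymethyl and β-geranyl groups; 16 prenyl bromide
Product: 18 C1-prenyl derivative of 15 (C1 epimers), via lithium enolate 17 (not isolated)
Conditions: LiN(i-Pr)2, THF, −78 → 0 °C; then 16, DMPU, −78 → 0 °C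
Reagents that add atoms: none
Why: Only C1 still has α-hydrogen, so the enolate is regiodefined and is alkylated by the allylic bromide (SN2); the C1 configuration is irrelevant because C1 is enolised again in step 13.

Step 10
Reactants: 19 3,4-dihydroxybenzaldehyde
Product: 20 3,4-bis(tert-butyldimethylsilyloxy)benzaldehyde
Conditions: TBSCl, imidazole, DMF, 25 °C
Reagents that add atoms: tert-butyldimethylsilyl chloride, CC(C)(C)[Si](C)(C)Cl
Why: Standard silylation of both phenols; the aryl silyl ethers tolerate organolithium reagents at low temperature, aqueous acid and oxidants, and fall off under the final basic hydrolysis.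

Step 11
Reactants: 20 3,4-bis(tert-butyldimethylsilyloxy)benzaldehyde
Product: 21 1,1-dibromo-2-[3,4-bis(tert-butyldimethylsilyloxy)phenyl]ethene
Conditions: CBr4, PPh3, CH2Cl2, 0 °C
Reagents that add atoms: carbon tetrabromide, BrC(Br)(Br)Br
Why: First stage of the Corey–Fuchs homologation (dibromomethylenation by the phosphorus ylide).

Step 12
Reactants: 21 1,1-dibromo-2-[3,4-bis(tert-butyldimethylsilyloxy)phenyl]ethene
Product: 23 3-[3,4-bis(tert-butyldimethylsilyloxy)phenyl]prop-2-ynal, via lithium acetylide 22 (not isolated)
Conditions: n-BuLi (2.1 equiv), THF, −78 °C; then DMF, −78 → 0 °C; aq. KH2PO4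
Reagents that add atoms: N,N-dimethylformamide, CN(C)C=O
Why: Second stage of the Corey–Fuchs sequence (bromine–lithium exchange, rearrangement and deprotonation to the acetylide) followed by formylation with DMF; the buffered quench protects the ynal.

Step 13
Reactants: 18 C1-prenyl derivative of 15; 23 3-[3,4-bis(tert-butyldimethylsilyloxy)phenyl]prop-2-ynal
Product: 25 aldol adduct with the C1 α-(1-hydroxy-3-arylprop-2-yn-1-yl) arm (carbinol epimers), via lithium enolate 24 (not isolated)
Conditions: LiN(i-Pr)2, THF, 0 °C; then 23, −78 °C; AcOH, −78 °C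
Reagents that add atoms: none
Why: Aldol addition of a fully substituted lithium enolate to a non-enolisable, sterically slim ynal. The aldehyde should add axially on the α face of C1, anti to the axial C8 methyl and trans to the C7 prenyl group, since the other half-chair would put the C5 geranyl and C7 prenyl groups syn-diaxial. The cold quench prevents retro-aldol cleavage.

Step 14
Reactants: 25 aldol adduct with the C1 α-(1-hydroxy-3-arylprop-2-yn-1-yl) arm
Product: 26 C1 aryl ynone with the C5 dimethoxymethyl arm
Conditions: Dess–Martin periodinane, NaHCO3, CH2Cl2, 0 → 25 °C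
Reagents that add atoms: none
Why: Buffered Dess–Martin oxidation of the propargylic alcohol removes the carbinol stereocentre; acetal, alkenes and aryl silyl ethers are inert.

Step 15
Reactants: 26 C1 aryl ynone with the C5 dimethoxymethyl arm
Product: 28 ring B ketone with C5 (E)-aldoxime and C1 aryl ynone, via keto aldehyde 27 (not isolated)
Conditions: 2 M HCl, THF, 25 °C; then NaOAc, NH2OH·HCl (1.1 equiv), EtOH/H2O, 0 °C
Reagents that add atoms: hydroxylamine hydrochloride, NO.Cl
Why: Acetal hydrolysis followed by oxime condensation in the same flask, so the non-enolisable keto aldehyde is never isolated; at pH about 5 and 0 °C the aldehyde should condense much faster than hydroxylamine adds to the aryl ynone, and the hindered aldoxime should form as the E isomer.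

Step 16
Reactants: 28 ring B ketone with C5 (E)-aldoxime and C1 aryl ynone
Product: 31 isoxazole-fused bicyclo[3.3.1]nonane-2,9-dione bis-silyl ether, via hydroximoyl chloride 29 (not isolated), via nitrile oxide 30 (not isolated)
Conditions: NCS, pyridine (cat.), CHCl3, 0 → 25 °C; then Et3N (slow addition), CHCl3 (high dilution), 25 → 40 °C
Reagents that add atoms: none
Why: Pyridine-buffered NCS chlorinates the aldoxime carbon to the hydroximoyl chloride 29, and slow addition of Et3N eliminates HCl to the nitrile oxide 30. The dipole then adds to the ynone in a concerted, asynchronous [3+2] cycloaddition that forms C4–C3 and the oxygen–aryl-carbon bond; the closest known reaction type is the intramolecular nitrile oxide–alkyne cycloaddition. Ring A closes as a six-membered carbocycle by exo attack of C4 on the proximal alkyne carbon C3 (tether C5–C9–C1–C2), and the five-membered isoxazole closes in the same event in the fused mode; the bridged regioisomer would need a seven-membered ring and is out of reach. No stereocentre is created and C1, C5 and C7 are untouched. The fused sense is also the electronically matched one, with the oxygen terminus bonding to the β-carbon of the ynone. Ring closure must beat furoxan dimerisation, which is secured by the quaternary C5 next to the dipole, by the 1,3-diaxial proximity of the two arms on the chair of ring B and by high dilution. The alkyne must beat the alkenes as dipolarophile, which is secured because the C1 and C7 prenyl groups are equatorial and trans to the dipole, and the geranyl group on C5 could only close a four- or five-membered bridged ring. Chlorination of the four trisubstituted alkenes is held back by the buffered, stoichiometric use of NCS at low temperature.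

Step 17
Reactants: 31 isoxazole-fused bicyclo[3.3.1]nonane-2,9-dione bis-silyl ether
Product: 32 C4-amino enaminone bis-silyl ether
Conditions: Mo(CO)6, MeCN/H2O, 80 °C
Reagents that add atoms: none
Why: Reductive N–O cleavage of an isoxazole by zerovalent molybdenum carbonyl in wet acetonitrile gives the β-enaminone; isolated alkenes, ketones and aryl silyl ethers are not reduced.

Step 18
Reactants: 32 C4-amino enaminone bis-silyl ether
Product: 33 CNP0160101.3 (target; C1 S, C5 S, C7 R for the tautomer written)
Conditions: NaOH (2 M, degassed), MeOH/THF, 60 °C, argon; then cold 1 M HCl to pH 3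
Reagents that add atoms: water, O
Why: Addition–elimination of hydroxide at C4 hydrolyses the vinylogous amide with loss of ammonia, and the same medium cleaves both aryl silyl ethers. The resulting enolate of the trione protects ring A from retro-Claisen attack, basic conditions avoid acid-induced cyclisation of the prenyl and geranyl groups, and exclusion of oxygen protects the catecholate.

## Compound list

1 | 2-methylbut-3-en-2-ol | CC(C)(O)C=C | starting material
2 | ethyl vinyl ether | C=COCC | starting material
3 | 3-(ethenyloxy)-3-methylbut-1-ene (formed in situ) | C=COC(C)(C)C=C | intermediate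
4 | 5-methylhex-4-enal | CC(C)=CCCC=O | intermediate
5 | but-3-en-2-one | CC(=O)C=C | starting material
6 | (2S)-2-(3-methylbut-2-en-1-yl)-5-oxohexanal (formed in situ) | CC(=O)CC[C@@H](CC=C(C)C)C=O | intermediate
7 | (4S)-4-(3-methylbut-2-en-1-yl)cyclohex-2-en-1-one | O=C1CC[C@@H](CC=C(C)C)C=C1 | intermediate
8 | trimethyl{[(3S,4S)-3-methyl-4-(3-methylbut-2-en-1-yl)cyclohex-1-en-1-yl]oxy}silane (3,4-trans) | C[Si](C)(C)OC1=C[C@@H](C)[C@H](CC=C(C)C)CC1 | intermediate
9 | (4S)-3-methyl-4-(3-methylbut-2-en-1-yl)cyclohex-2-en-1-one | O=C1CC[C@@H](CC=C(C)C)C(C)=C1 | intermediate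
10 | (4S)-3,3-dimethyl-4-(3-methylbut-2-en-1-yl)cyclohexan-1-one (ring B ketone) | O=C1CC[C@@H](CC=C(C)C)C(C)(C)C1 | intermediate
11 | geranyl bromide | CC(C)=CCC/C(C)=C/CBr | starting material
12 | kinetic lithium enolate of 10, C9=C5 (formed in situ) | [Li]OC1=CC[C@@H](CC=C(C)C)C(C)(C)C1 | intermediate
13 | C5-geranyl ring B ketone, C5 epimers, C7 as in 10 | CC(C)=CCC/C(C)=C/CC1C[C@@H](CC=C(C)C)C(C)(C)CC1=O | intermediate
14 | C9 trimethylsilyl enol ether of 13 with the C9=C5 double bond | CC(C)=CCC/C(C)=C/CC1=C(O[Si](C)(C)C)CC(C)(C)[C@H](CC=C(C)C)C1 | intermediate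
15 | ring B ketone with C5 α-dimethoxymethyl (trans to the C7 prenyl group) and C5 β-geranyl | CC(C)=CCC/C(C)=C/C[C@@]1(C(OC)OC)C[C@@H](CC=C(C)C)C(C)(C)CC1=O | intermediate
16 | prenyl bromide | CC(C)=CCBr | starting material
17 | lithium enolate of 15, C9=C1 (formed in situ) | CC(C)=CCC/C(C)=C/C[C@@]1(C(OC)OC)C[C@@H](CC=C(C)C)C(C)(C)C=C1O[Li] | intermediate
18 | C1-prenyl derivative of 15, C1 epimers | CC(C)=CCC/C(C)=C/C[C@@]1(C(OC)OC)C[C@@H](CC=C(C)C)C(C)(C)C(CC=C(C)C)C1=O | intermediate
19 | 3,4-dihydroxybenzaldehyde | O=Cc1ccc(O)c(O)c1 | starting material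
20 | 3,4-bis(tert-butyldimethylsilyloxy)benzaldehyde | O=Cc1ccc(O[Si](C)(C)C(C)(C)C)c(O[Si](C)(C)C(C)(C)C)c1 | intermediate
21 | 1,1-dibromo-2-[3,4-bis(tert-butyldimethylsilyloxy)phenyl]ethene | BrC(Br)=Cc1ccc(O[Si](C)(C)C(C)(C)C)c(O[Si](C)(C)C(C)(C)C)c1 | intermediate
22 | lithium [3,4-bis(tert-butyldimethylsilyloxy)phenyl]acetylide (formed in situ) | [Li]C#Cc1ccc(O[Si](C)(C)C(C)(C)C)c(O[Si](C)(C)C(C)(C)C)c1 | intermediate
23 | 3-[3,4-bis(tert-butyldimethylsilyloxy)phenyl]prop-2-ynal | O=CC#Cc1ccc(O[Si](C)(C)C(C)(C)C)c(O[Si](C)(C)C(C)(C)C)c1 | intermediate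
24 | lithium enolate of 18, C9=C1 (formed in situ) | CC(C)=CCC/C(C)=C/C[C@@]1(C(OC)OC)C[C@@H](CC=C(C)C)C(C)(C)C(CC=C(C)C)=C1O[Li] | intermediate
25 | aldol adduct: C1 α-(1-hydroxy-3-arylprop-2-yn-1-yl), C1 β-prenyl, C5 α-dimethoxymethyl, C5 β-geranyl ring B ketone, carbinol epimers | CC(C)=CCC/C(C)=C/C[C@@]1(C(OC)OC)C[C@@H](CC=C(C)C)C(C)(C)[C@](CC=C(C)C)(C(O)C#Cc2ccc(O[Si](C)(C)C(C)(C)C)c(O[Si](C)(C)C(C)(C)C)c2)C1=O | intermediate
26 | C1 α-(3-arylprop-2-ynoyl) ring B ketone with the C5 α-dimethoxymethyl arm | CC(C)=CCC/C(C)=C/C[C@@]1(C(OC)OC)C[C@@H](CC=C(C)C)C(C)(C)[C@](CC=C(C)C)(C(=O)C#Cc2ccc(O[Si](C)(C)C(C)(C)C)c(O[Si](C)(C)C(C)(C)C)c2)C1=O | intermediate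
27 | C5 α-formyl, C1 α-(3-arylprop-2-ynoyl) ring B ketone (formed in situ) | CC(C)=CCC/C(C)=C/C[C@@]1(C=O)C[C@@H](CC=C(C)C)C(C)(C)[C@](CC=C(C)C)(C(=O)C#Cc2ccc(O[Si](C)(C)C(C)(C)C)c(O[Si](C)(C)C(C)(C)C)c2)C1=O | intermediate
28 | ring B ketone with C5 α-(E)-aldoxime and C1 α-aryl ynone, bis-silyl ether (key-step precursor) | CC(C)=CCC/C(C)=C/C[C@@]1(/C=N/O)C[C@@H](CC=C(C)C)C(C)(C)[C@](CC=C(C)C)(C(=O)C#Cc2ccc(O[Si](C)(C)C(C)(C)C)c(O[Si](C)(C)C(C)(C)C)c2)C1=O | intermediate
29 | C5 hydroximoyl chloride of 28 (formed in situ) | CC(C)=CCC/C(C)=C/C[C@@]1(C(Cl)=NO)C[C@@H](CC=C(C)C)C(C)(C)[C@](CC=C(C)C)(C(=O)C#Cc2ccc(O[Si](C)(C)C(C)(C)C)c(O[Si](C)(C)C(C)(C)C)c2)C1=O | intermediate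
30 | C4 nitrile oxide (formed in situ) | CC(C)=CCC/C(C)=C/C[C@@]1(C#[N+][O-])C[C@@H](CC=C(C)C)C(C)(C)[C@](CC=C(C)C)(C(=O)C#Cc2ccc(O[Si](C)(C)C(C)(C)C)c(O[Si](C)(C)C(C)(C)C)c2)C1=O | intermediate
31 | isoxazole-fused bicyclo[3.3.1]nonane-2,9-dione, bis-silyl ether (key-step product) | CC(C)=CCC/C(C)=C/C[C@]12C[C@@H](CC=C(C)C)C(C)(C)[C@](CC=C(C)C)(C(=O)c3c1noc3-c4ccc(O[Si](C)(C)C(C)(C)C)c(O[Si](C)(C)C(C)(C)C)c4)C2=O | intermediate
32 | C4-amino enaminone of the bicyclic 2,9-dione with C3 aroyl, bis-silyl ether | CC(C)=CCC/C(C)=C/C[C@]12C[C@@H](CC=C(C)C)C(C)(C)[C@](CC=C(C)C)(C(=O)C(C(=O)c3ccc(O[Si](C)(C)C(C)(C)C)c(O[Si](C)(C)C(C)(C)C)c3)=C1N)C2=O | intermediate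
33 | CNP0160101.3: 3-(3,4-dihydroxybenzoyl)-5-geranyl-4-hydroxy-8,8-dimethyl-1,7-diprenylbicyclo[3.3.1]non-3-ene-2,9-dione | CC(C)=CCC/C(C)=C/C[C@]12C[C@@H](CC=C(C)C)C(C)(C)[C@](CC=C(C)C)(C(=O)C(C(=O)c3ccc(O)c(O)c3)=C1O)C2=O | target

## Step count and least certain steps

Total: 18 steps. Longest linear sequence: 15 steps (steps 1–9, then 13–18). The ynal 23 is made in 3 steps (10–12) and joins at step 13.

**Step 16 (key step).** Electrophilic chlorination of the trisubstituted alkenes may compete with chlorination of the oxime. Conjugate addition of chloride or amine to the ynone, or dimerisation of the dipole if ring closure is slow, may also intervene. Fallback, from 28 back to 31: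
- Luche reduction (NaBH4, CeCl3·7H2O, MeOH, −78 °C) of the ynone carbonyl gives the propargylic alcohol oxime F1.
- Halogen-free oxidation with PhI(OAc)2 in MeOH at 0 °C generates the nitrile oxide, which adds to the unactivated alkyne to give the isoxazolyl carbinol F2.
- Dess–Martin oxidation of this carbinol gives 31.

**Step 13.** Enolisation of the shielded C1–H may be incomplete. The aldol addition may revert, driven by relief of the 1,3-diaxial strain between the two arms. Fallback, from 18 back to 25:
- Enolate 24 is trapped with monomeric formaldehyde to give the C1 hydroxymethyl ketone F3.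
- Dess–Martin oxidation gives the keto aldehyde F4.
- Addition of acetylide 22 in the presence of CeCl3 at −78 °C with a cold NH4Cl quench gives 25.

**Step 18.** Hydroxide addition to the neopentylic C4 may be slow, so that retro-Claisen opening or oxidation of the catecholate competes. Fallback, from 32 to 33:
- Boc2O and DMAP in MeCN activate the nitrogen as the N-Boc enaminone F5.
- LiOH in degassed THF/H2O at 25 °C then expels tert-butyl carbamate and cleaves the silyl ethers to give 33.

**Step 15.** Hydrolysis of the neopentylic β-keto acetal may need acid strong enough to hydrate or cyclise the prenyl groups. Hydroxylamine may add to the ynone in competition with oxime formation. Fallback, from 25 (before the ynone exists) back to 28: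
- 2 M HCl in THF gives the hydroxy aldehyde F6, in equilibrium with its lactol.
- O-(tetrahydro-2H-pyran-2-yl)hydroxylamine and pyridine in EtOH give the O-tetrahydropyranyl oxime alcohol F7.
- Dess–Martin oxidation gives the O-tetrahydropyranyl oxime ynone F8.
- PPTS in EtOH at 40 °C releases 28.

**Step 9.** C-alkylation at the neopentylic enolate carbon may be slow, with O-alkylation competing. Fallback, from 15 back to 18:
- KN(SiMe3)2 and allyl chloroformate give the allyl enol carbonate F9.
- Pd(PPh3)4 (zerovalent palladium) in THF brings about decarboxylative Tsuji–Trost allylation to the C1 allyl ketone F10.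
- Cross-metathesis with 2-methylbut-2-ene and the second-generation Grubbs catalyst RuCl2(=CHPh)(H2IMes)(PCy3) gives 18; the trisubstituted alkenes should remain spectators.

## Further compounds

F1 | step 16 | propargylic alcohol oxime (C2 carbinol epimers) | CC(C)=CCC/C(C)=C/C[C@@]1(/C=N/O)C[C@@H](CC=C(C)C)C(C)(C)[C@](CC=C(C)C)(C(O)C#Cc2ccc(O[Si](C)(C)C(C)(C)C)c(O[Si](C)(C)C(C)(C)C)c2)C1=O
F2 | step 16 | isoxazolyl carbinol (C2 carbinol epimers) | CC(C)=CCC/C(C)=C/C[C@]12C[C@@H](CC=C(C)C)C(C)(C)[C@](CC=C(C)C)(C(O)c3c1noc3-c4ccc(O[Si](C)(C)C(C)(C)C)c(O[Si](C)(C)C(C)(C)C)c4)C2=O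
F3 | step 13 | C1 α-hydroxymethyl ketone | CC(C)=CCC/C(C)=C/C[C@@]1(C(OC)OC)C[C@@H](CC=C(C)C)C(C)(C)[C@](CC=C(C)C)(CO)C1=O
F4 | step 13 | C1 α-formyl ketone | CC(C)=CCC/C(C)=C/C[C@@]1(C(OC)OC)C[C@@H](CC=C(C)C)C(C)(C)[C@](CC=C(C)C)(C=O)C1=O
F5 | step 18 | N-Boc enaminone | CC(C)=CCC/C(C)=C/C[C@]12C[C@@H](CC=C(C)C)C(C)(C)[C@](CC=C(C)C)(C(=O)C(C(=O)c3ccc(O[Si](C)(C)C(C)(C)C)c(O[Si](C)(C)C(C)(C)C)c3)=C1NC(=O)OC(C)(C)C)C2=O
F6 | step 15 | C5 α-formyl propargylic alcohol (carbinol epimers) | CC(C)=CCC/C(C)=C/C[C@@]1(C=O)C[C@@H](CC=C(C)C)C(C)(C)[C@](CC=C(C)C)(C(O)C#Cc2ccc(O[Si](C)(C)C(C)(C)C)c(O[Si](C)(C)C(C)(C)C)c2)C1=O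
F7 | step 15 | O-tetrahydropyranyl oxime propargylic alcohol (carbinol and acetal epimers) | CC(C)=CCC/C(C)=C/C[C@@]1(/C=N/OC3CCCCO3)C[C@@H](CC=C(C)C)C(C)(C)[C@](CC=C(C)C)(C(O)C#Cc2ccc(O[Si](C)(C)C(C)(C)C)c(O[Si](C)(C)C(C)(C)C)c2)C1=O
F8 | step 15 | O-tetrahydropyranyl oxime ynone (acetal epimers) | CC(C)=CCC/C(C)=C/C[C@@]1(/C=N/OC3CCCCO3)C[C@@H](CC=C(C)C)C(C)(C)[C@](CC=C(C)C)(C(=O)C#Cc2ccc(O[Si](C)(C)C(C)(C)C)c(O[Si](C)(C)C(C)(C)C)c2)C1=O
F9 | step 9 | allyl enol carbonate of 15 (C9=C1) | CC(C)=CCC/C(C)=C/C[C@@]1(C(OC)OC)C[C@@H](CC=C(C)C)C(C)(C)C=C1OC(=O)OCC=C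
F10 | step 9 | C1 allyl ketone (C1 epimers) | CC(C)=CCC/C(C)=C/C[C@@]1(C(OC)OC)C[C@@H](CC=C(C)C)C(C)(C)C(CC=C)C1=O
A1 | alternative 1 | bicyclic trione with C5 hydrogen, C1 prenyl and equatorial C7 formyl | [C@H]12C[C@@H](C=O)C(C)(C)[C@](CC=C(C)C)(C(=O)C=C1O)C2=O
A2 | alternative 1 | achiral 2-prenyl-2-(3-formyl-2-methylbut-3-en-2-yl)cyclohexane-1,3,5-trione | CC(C)=CCC1(C(C)(C)C(=C)C=O)C(=O)CC(=O)CC1=O
A3 | alternative 2 | bicyclic C2 methyl enol ether with C5 geranyl, C7 prenyl and C1 silyloxyethyl | CC(C)=CCC/C(C)=C/C[C@]12C[C@@H](CC=C(C)C)C(C)(C)[C@](CCO[Si](C)(C)C(C)(C)C)(C(OC)=CC1=O)C2=O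
A4 | alternative 2 | ring A bromide with C5 geranyl, C1 1,1-dimethylallyl and C1 silyloxyethyl | CC(C)=CCC/C(C)=C/CC1(Br)C(=O)C=C(OC)[C@@](CCO[Si](C)(C)C(C)(C)C)(C(C)(C)C=C)C1=O
A5 | alternative 2 | (2-methylbut-3-en-2-yl)sulfonylbenzene | C=CC(C)(C)S(=O)(=O)c1ccccc1
A6 | alternative 3 | 5-geranyl-4-methoxy-8,8-dimethyl-7-prenylbicyclo[3.3.1]non-3-en-9-one | CC(C)=CCC/C(C)=C/C[C@]12C[C@@H](CC=C(C)C)C(C)(C)[C@H](CC=C1OC)C2=O
A7 | alternative 3 | 1,5-dimethoxycyclohexa-1,4-diene with C5 geranyl and the C6–C7–C8 tertiary alcohol chain | CC(C)=CCC/C(C)=C/CC1(C[C@@H](CC=C(C)C)C(C)(C)O)C(OC)=CCC=C1OC
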